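**Plan**
1. Retrosynthesis: acetates, acetonide/silyl ether and the C18 ester are end-game adjustments; the C19 methyl group is traced back to a carboxyl group (CH3 ⇐ CH2I ⇐ CH2OH ⇐ CO2H).
2. C4–C5 is then cut by a retro-Claisen step. C5 is allylic to the C1=C10 double bond of ring A and C4 carries carboxyl-level carbons, so ring A is a γ,δ-unsaturated acid; its allylic oxygen would sit on C1, only C2 and C3 away from C4, so ester and allyl part are tied into δ-lactone 17.
3. 17 is cut at C3–C4 (malonate Michael addition), C1–C10/C1–C2 (carbonylative coupling of ring B enol triflate 12), C13–C16 (methyl Grignard), C9–C11 (Michael addition to vinyl ketone 3) and C8–C17 (conjugate addition to 2-methylcyclohexenone).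
4. Forward: ring B is bought, the side chain is joined at C9 and finished, the C10 arm is built and closed to the temporary lactone ring, and ring A arises last by the lactone-to-carbocycle switch. The helpers leave afterwards: the C1 oxygen in the key step, the C19 carboxyl by reduction to methyl.
5. Stereochemistry: C8 from the Cu(OTf)2/NHC catalyst, C9 from C8 (anti attack), C14 from the chiral pool, C13 from C14 (chelate), C1 from the oxazaborolidine. C5 and C4 both come from C1 through the boat-like [3,3] shift, after which C1 is trigonal.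

Key step: step 11

Remark: positions follow the halimane skeleton of the target ("halim-1(10)-ene": decalin C1–C10 with C1=C10, side chain C11–C16 on C9, C17 on C8, C18 carboxyl and C19 methyl on C4, C20 on C9). SC stands for the (3S)-3-[(4R)-2,2-dimethyl-1,3-dioxolan-4-yl]-3-(triethylsilyloxy)butyl group. Compound 17 is carried as C4 epimers, since C4 is trigonal in 18.

Step 1
Reactants: 1 methyl (4R)-2,2-dimethyl-1,3-dioxolane-4-carboxylate
Product: 2 (4R)-N-methoxy-N,2,2-trimethyl-1,3-dioxolane-4-carboxamide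
Conditions: MeNH(OMe)·HCl, i-PrMgCl, THF, −20 °C
Reagents that add atoms: N,O-dimethylhydroxylamine hydrochloride (CNOC.Cl)
Why: Weinreb amide formation by aminolysis of the ester with the chloromagnesium amide, fast at −20 °C, which should leave the α-alkoxy stereocentre (C14) untouched.

Step 2
Reactants: 2 (4R)-N-methoxy-N,2,2-trimethyl-1,3-dioxolane-4-carboxamide
Product: 3 1-[(4R)-2,2-dimethyl-1,3-dioxolan-4-yl]prop-2-en-1-one
Conditions: CH2=CHMgBr, THF, −78 → 0 °C; cold aq. HCl quench
Reagents that add atoms: vinylmagnesium bromide (C=C[Mg]Br)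
Why: Weinreb ketone synthesis: the chelated tetrahedral adduct survives until the quench, so only one vinyl group adds, and the cold acidic quench keeps the released amine from adding to the enone.

Step 3
Reactants: 4 2-methylcyclohex-2-en-1-one
Product: 6 trimethyl{[(3R)-2,3-dimethylcyclohex-1-en-1-yl]oxy}silane, via bromomagnesium enolate 5 (not isolated)
Conditions: MeMgBr, Cu(OTf)2 (3 mol %), chiral imidazolinium-derived NHC ligand (4 mol %, enantiomer giving the 3R adduct), Et2O, −30 °C; then Me3SiCl, Et3N, DMPU, −30 → 0 °C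
Reagents that add atoms: methylmagnesium bromide (C[Mg]Br); chlorotrimethylsilane (C[Si](C)(C)Cl)
Why: Asymmetric conjugate addition of a Grignard reagent to an α-substituted cyclic enone, in which the chiral NHC complex formed from Cu(OTf)2 selects the enone face and sets C8 as R, followed by O-silylation of the regiodefined enolate.

Step 4
Reactants: 6 trimethyl{[(3R)-2,3-dimethylcyclohex-1-en-1-yl]oxy}silane; 3 1-[(4R)-2,2-dimethyl-1,3-dioxolan-4-yl]prop-2-en-1-one
Product: 8 (2S,3R)-2-{3-[(4R)-2,2-dimethyl-1,3-dioxolan-4-yl]-3-oxopropyl}-2,3-dimethylcyclohexan-1-one, via silyl enol ether 7 (not isolated)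
Conditions: Tf2NH (3 mol %), CH2Cl2, −78 °C; then aq. citric acid, THF, 0 °C
Reagents that add atoms: none
Why: Mukaiyama–Michael addition: the C8 methyl group sits pseudoaxial to avoid A(1,2) strain with the C9 methyl group, so the enone should attack C9 from the opposite face and place the chain trans to the C8 methyl group (C9 S), the silyl enol ether of the adduct being hydrolysed on work-up.

Step 5
Reactants: 8 (2S,3R)-2-{3-[(4R)-2,2-dimethyl-1,3-dioxolan-4-yl]-3-oxopropyl}-2,3-dimethylcyclohexan-1-one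
Product: 9 (2S,3R)-2-{(3S)-3-[(4R)-2,2-dimethyl-1,3-dioxolan-4-yl]-3-hydroxybutyl}-2,3-dimethylcyclohexan-1-one
Conditions: MeMgBr (1.2 equiv), Et2O/CH2Cl2, −78 °C; aq. NH4Cl
Reagents that add atoms: methylmagnesium bromide (C[Mg]Br)
Why: Chelation-controlled (Cram chelate) Grignard addition to an α-alkoxy ketone: magnesium bridges the C13 carbonyl and the C14 ring oxygen, the methyl group enters from the side of the C14 hydrogen and should give 13S, while the ring ketone next to quaternary C9 should not react at −78 °C.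

Step 6
Reactants: 9 (2S,3R)-2-{(3S)-3-[(4R)-2,2-dimethyl-1,3-dioxolan-4-yl]-3-hydroxybutyl}-2,3-dimethylcyclohexan-1-one
Product: 10 (2S,3R)-2,3-dimethyl-2-SC-cyclohexan-1-one
Conditions: Et3SiOTf, 2,6-lutidine, CH2Cl2, −78 → 0 °C
Reagents that add atoms: triethylsilyl trifluoromethanesulfonate (CC[Si](CC)(CC)OS(=O)(=O)C(F)(F)F)
Why: Silylation of a tertiary alcohol with a silyl triflate and a hindered base, which masks the C13 hydroxyl group against the later enolisation, iodination and radical steps.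

Step 7
Reactants: 10 (2S,3R)-2,3-dimethyl-2-SC-cyclohexan-1-one
Product: 12 (5R,6S)-5,6-dimethyl-6-SC-cyclohex-1-en-1-yl trifluoromethanesulfonate, via potassium enolate 11 (not isolated)
Conditions: KN(SiMe3)2, THF, −78 °C; then PhNTf2, −78 → 0 °C
Reagents that add atoms: N-phenylbis(trifluoromethanesulfonimide) (O=S(=O)(N(c1ccccc1)S(=O)(=O)C(F)(F)F)C(F)(F)F)
Why: Enol triflate formation: C9 is quaternary, so the ketone can only be deprotonated at C5, and O-sulfonylation of the enolate fixes the C5=C10 double bond.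

Step 8
Reactants: 12 (5R,6S)-5,6-dimethyl-6-SC-cyclohex-1-en-1-yl trifluoromethanesulfonate
Product: 13 1-[(5R,6S)-5,6-dimethyl-6-SC-cyclohex-1-en-1-yl]prop-2-en-1-one
Conditions: CH2=CHSnBu3, CO (1 atm), Pd(PPh3)4 (5 mol %), LiCl, THF, 55 °C
Reagents that add atoms: carbon monoxide ([C-]#[O+]); tributyl(vinyl)stannane (C=C[Sn](CCCC)(CCCC)CCCC)
Why: Carbonylative Stille coupling: oxidative addition of the enol triflate to zerovalent palladium from Pd(PPh3)4, CO insertion and transmetallation from the vinylstannane should give the cross-conjugated dienone and install C1 to C3.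

Step 9
Reactants: 13 1-[(5R,6S)-5,6-dimethyl-6-SC-cyclohex-1-en-1-yl]prop-2-en-1-one; 14 dimethyl malonate
Product: 15 dimethyl 2-{3-[(5R,6S)-5,6-dimethyl-6-SC-cyclohex-1-en-1-yl]-3-oxopropyl}propanedioate
Conditions: 14 (3 equiv), K2CO3 (20 mol %), THF, 0 °C → rt
Reagents that add atoms: none
Why: Base-catalysed Michael addition of a malonate, expected only at the unsubstituted vinyl terminus (C3) because the β-carbon of the cyclohexenyl enone (C5) is shielded by the α-substituent and by quaternary C9.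

Step 10
Reactants: 15 dimethyl 2-{3-[(5R,6S)-5,6-dimethyl-6-SC-cyclohex-1-en-1-yl]-3-oxopropyl}propanedioate
Product: 17 methyl (6S)-6-[(5R,6S)-5,6-dimethyl-6-SC-cyclohex-1-en-1-yl]-2-oxooxane-3-carboxylate (both C3 epimers), via hydroxy diester 16 (not isolated)
Conditions: (R)-2-methyl-CBS-oxazaborolidine (20 mol %), catecholborane, toluene, −78 °C; MeOH quench; then DBU (10 mol %), toluene, 40 °C
Reagents that add atoms: none
Why: Corey–Bakshi–Shibata reduction, in which the (R)-oxazaborolidine treats the bulky cyclohexenyl group as the large and the CH2 chain as the small substituent and should give the 1S carbinol, followed by base-catalysed lactonisation of one malonate ester to the δ-lactone.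

Step 11
Reactants: 17 methyl (6S)-6-[(5R,6S)-5,6-dimethyl-6-SC-cyclohex-1-en-1-yl]-2-oxooxane-3-carboxylate
Product: 20 (4S,5S,8R,9S,13S,14R)-14,15-(isopropylidenedioxy)-18-methoxy-18-oxo-13-(triethylsilyloxy)halim-1(10)-en-19-oic acid (C19 carboxyl trans to H5; C18 ester cis to H5), via silyl ketene acetal 18 (not isolated), via silyl ester 19 (not isolated)
Conditions: t-BuMe2SiOTf, Et3N, toluene, 0 °C; then 110 °C; then AcOH, THF/H2O, rt
Reagents that add atoms: none
Why: Soft enolisation of the malonate-type lactone gives ketene acetal 18, whose C4=C(OSi)–O–C1–C10=C5 array undergoes a [3,3]-sigmatropic (Ireland–Claisen) shift in which the C1–O bond breaks as the C4–C5 bond forms and the double bond moves to C1=C10; the closest known reaction types are the Claisen rearrangement of silyl ketene acetals of 6-alkenyl δ-lactones and dioxanones and the [3,3] shift of silyl ketene acetals of allyl malonates. Ring A closes in this one event as the carbocycle C4–C3–C2–C1–C10–C5, and the C2–C3 tether between the two termini forces a boat-like, bicyclo[2.2.2]-type transition state because no chair can be reached. C5 is controlled by the C1 carbinol centre: the shift is suprafacial on the allyl unit, so the 1S oxygen delivers C4 to the α face of C5 (H5 β). C4 is controlled by the ring-fixed ketene acetal geometry in the boat: the lactone carbon lies over C10 and ends trans to H5 (the future C19 methyl), and the spectator ester ends cis to H5 (the future C18 acid). The step needs regioselectivity (only C5 can be reached, since bonding at C1 would give a four-membered ring), the right silyl tautomer (silyl exchange between the two carbonyl oxygens is fast and only the lactone ketene acetal can rearrange) and survival of the new carboxyl group (no acetate or fluoride and a mild work-up avoid decarboxylation of the malonic half ester).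

Step 12
Reactants: 20 (4S,5S,8R,9S,13S,14R)-14,15-(isopropylidenedioxy)-18-methoxy-18-oxo-13-(triethylsilyloxy)halim-1(10)-en-19-oic acid
Product: 22 methyl (4S,5S,8R,9S,13S,14R)-19-hydroxy-14,15-(isopropylidenedioxy)-13-(triethylsilyloxy)halim-1(10)-en-18-oate, via acyl imidazole 21 (not isolated)
Conditions: 1,1'-carbonyldiimidazole, THF, rt; then NaBH4, H2O, 0 °C
Reagents that add atoms: none
Why: Chemoselective reduction of a carboxylic acid beside an ester through its acyl imidazole, which NaBH4 reduces to the primary alcohol while the hindered methyl ester is left alone.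

Step 13
Reactants: 22 methyl (4S,5S,8R,9S,13S,14R)-19-hydroxy-14,15-(isopropylidenedioxy)-13-(triethylsilyloxy)halim-1(10)-en-18-oate
Product: 23 methyl (4R,5S,8R,9S,13S,14R)-19-iodo-14,15-(isopropylidenedioxy)-13-(triethylsilyloxy)halim-1(10)-en-18-oate
Conditions: I2, PPh3, imidazole, toluene, 80 °C
Reagents that add atoms: iodine (II)
Why: Appel-type iodination of a primary alcohol; the neopentyl position is expected to need heat but cannot eliminate.

Step 14
Reactants: 23 methyl (4R,5S,8R,9S,13S,14R)-19-iodo-14,15-(isopropylidenedioxy)-13-(triethylsilyloxy)halim-1(10)-en-18-oate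
Product: 24 methyl (4S,5S,8R,9S,13S,14R)-14,15-(isopropylidenedioxy)-13-(triethylsilyloxy)halim-1(10)-en-18-oate
Conditions: Bu3SnH, AIBN (cat.), toluene, 80 °C
Reagents that add atoms: none
Why: Radical chain dehalogenation with tributyltin hydride turns CH2I into the C19 methyl group; the primary radical has only highly strained cyclisations onto C1=C10 open to it.

Step 15
Reactants: 24 methyl (4S,5S,8R,9S,13S,14R)-14,15-(isopropylidenedioxy)-13-(triethylsilyloxy)halim-1(10)-en-18-oate
Product: 25 (4S,5S,8R,9S,13S,14R)-14,15-(isopropylidenedioxy)-13-(triethylsilyloxy)halim-1(10)-en-18-oic acid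
Conditions: NaSEt, DMF, 100 °C; then aq. HCl to pH 3
Reagents that add atoms: none
Why: Cleavage of the hindered methyl ester by SN2 attack of thiolate at the O-methyl carbon, which avoids addition to the neopentyl carbonyl group and should leave acetal and silyl ether intact.

Step 16
Reactants: 25 (4S,5S,8R,9S,13S,14R)-14,15-(isopropylidenedioxy)-13-(triethylsilyloxy)halim-1(10)-en-18-oic acid
Product: 26 (4S,5S,8R,9S,13S,14R)-13,14,15-trihydroxyhalim-1(10)-en-18-oic acid
Conditions: 1 M aq. HCl, THF, rt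
Reagents that add atoms: none
Why: Acid-catalysed hydrolysis of the acetonide and the silyl ether; dilute acid at room temperature is not expected to protonate the trisubstituted C1=C10 double bond.

Step 17
Reactants: 26 (4S,5S,8R,9S,13S,14R)-13,14,15-trihydroxyhalim-1(10)-en-18-oic acid
Product: 28 (4S,5S,8R,9S,13S,14R)-14,15-diacetoxy-13-hydroxyhalim-1(10)-en-18-oic acid (target), via mixed anhydride 27 (not isolated)
Conditions: Ac2O, pyridine, 0 °C → rt; then H2O, THF, rt
Reagents that add atoms: acetic anhydride (CC(=O)OC(C)=O)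
Why: Acetylation of the primary and the secondary hydroxyl group in pyridine, under which the tertiary C13 hydroxyl group should not react; the mixed anhydride formed at the carboxyl group is hydrolysed by water before isolation.

**Compound list**
1 | methyl (4R)-2,2-dimethyl-1,3-dioxolane-4-carboxylate | CC1(C)OC[C@@H](O1)C(=O)OC | starting material
2 | (4R)-N-methoxy-N,2,2-trimethyl-1,3-dioxolane-4-carboxamide | CC1(C)OC[C@@H](O1)C(=O)N(C)OC | intermediate
3 | 1-[(4R)-2,2-dimethyl-1,3-dioxolan-4-yl]prop-2-en-1-one | CC1(C)OC[C@@H](O1)C(=O)C=C | intermediate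
4 | 2-methylcyclohex-2-en-1-one | CC1=CCCCC1=O | starting material
5 | bromomagnesium (3R)-2,3-dimethylcyclohex-1-en-1-olate | CC1=C(O[Mg]Br)CCC[C@H]1C | intermediate (not isolated)
6 | trimethyl{[(3R)-2,3-dimethylcyclohex-1-en-1-yl]oxy}silane | CC1=C(O[Si](C)(C)C)CCC[C@H]1C | intermediate
7 | (2S,3R)-2-{3-[(4R)-2,2-dimethyl-1,3-dioxolan-4-yl]-3-(trimethylsilyloxy)prop-2-en-1-yl}-2,3-dimethylcyclohexan-1-one | CC1(C)OC[C@@H](O1)C(O[Si](C)(C)C)=CC[C@]2(C)C(=O)CCC[C@H]2C | intermediate (not isolated)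
8 | (2S,3R)-2-{3-[(4R)-2,2-dimethyl-1,3-dioxolan-4-yl]-3-oxopropyl}-2,3-dimethylcyclohexan-1-one | CC1(C)OC[C@@H](O1)C(=O)CC[C@]2(C)C(=O)CCC[C@H]2C | intermediate
9 | (2S,3R)-2-{(3S)-3-[(4R)-2,2-dimethyl-1,3-dioxolan-4-yl]-3-hydroxybutyl}-2,3-dimethylcyclohexan-1-one | CC1(C)OC[C@@H](O1)[C@@](C)(O)CC[C@]2(C)C(=O)CCC[C@H]2C | intermediate
10 | (2S,3R)-2,3-dimethyl-2-SC-cyclohexan-1-one (triethylsilyl ether of 9) | CC1(C)OC[C@@H](O1)[C@@](C)(O[Si](CC)(CC)CC)CC[C@]2(C)C(=O)CCC[C@H]2C | intermediate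
11 | potassium (5R,6S)-5,6-dimethyl-6-SC-cyclohex-1-en-1-olate | CC1(C)OC[C@@H](O1)[C@@](C)(O[Si](CC)(CC)CC)CC[C@]2(C)C(O[K])=CCC[C@H]2C | intermediate (not isolated)
12 | (5R,6S)-5,6-dimethyl-6-SC-cyclohex-1-en-1-yl trifluoromethanesulfonate | CC1(C)OC[C@@H](O1)[C@@](C)(O[Si](CC)(CC)CC)CC[C@]2(C)C(OS(=O)(=O)C(F)(F)F)=CCC[C@H]2C | intermediate
13 | 1-[(5R,6S)-5,6-dimethyl-6-SC-cyclohex-1-en-1-yl]prop-2-en-1-one | CC1(C)OC[C@@H](O1)[C@@](C)(O[Si](CC)(CC)CC)CC[C@]2(C)C(C(=O)C=C)=CCC[C@H]2C | intermediate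
14 | dimethyl malonate | COC(=O)CC(=O)OC | starting material
15 | dimethyl 2-{3-[(5R,6S)-5,6-dimethyl-6-SC-cyclohex-1-en-1-yl]-3-oxopropyl}propanedioate | CC1(C)OC[C@@H](O1)[C@@](C)(O[Si](CC)(CC)CC)CC[C@]2(C)C(C(=O)CCC(C(=O)OC)C(=O)OC)=CCC[C@H]2C | intermediate
16 | dimethyl 2-{(3S)-3-[(5R,6S)-5,6-dimethyl-6-SC-cyclohex-1-en-1-yl]-3-hydroxypropyl}propanedioate | CC1(C)OC[C@@H](O1)[C@@](C)(O[Si](CC)(CC)CC)CC[C@]2(C)C([C@@H](O)CCC(C(=O)OC)C(=O)OC)=CCC[C@H]2C | intermediate (not isolated)
17 | methyl (6S)-6-[(5R,6S)-5,6-dimethyl-6-SC-cyclohex-1-en-1-yl]-2-oxooxane-3-carboxylate (both C3 epimers) | CC1(C)OC[C@@H](O1)[C@@](C)(O[Si](CC)(CC)CC)CC[C@]2(C)C([C@@H]3CCC(C(=O)OC)C(=O)O3)=CCC[C@H]2C | intermediate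
18 | methyl (2S)-6-(tert-butyldimethylsilyloxy)-2-[(5R,6S)-5,6-dimethyl-6-SC-cyclohex-1-en-1-yl]-3,4-dihydro-2H-pyran-5-carboxylate | CC1(C)OC[C@@H](O1)[C@@](C)(O[Si](CC)(CC)CC)CC[C@]2(C)C([C@@H]3CCC(C(=O)OC)=C(O[Si](C)(C)C(C)(C)C)O3)=CCC[C@H]2C | intermediate (not isolated)
19 | 19-(tert-butyldimethylsilyl) 18-methyl (4R,5S,8R,9S,13S,14R)-14,15-(isopropylidenedioxy)-13-(triethylsilyloxy)halim-1(10)-ene-18,19-dioate | CC1(C)OC[C@@H](O1)[C@@](C)(O[Si](CC)(CC)CC)CC[C@]2(C)C3=CCC[C@](C(=O)O[Si](C)(C)C(C)(C)C)(C(=O)OC)[C@H]3CC[C@H]2C | intermediate (not isolated)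
20 | (4S,5S,8R,9S,13S,14R)-14,15-(isopropylidenedioxy)-18-methoxy-18-oxo-13-(triethylsilyloxy)halim-1(10)-en-19-oic acid | CC1(C)OC[C@@H](O1)[C@@](C)(O[Si](CC)(CC)CC)CC[C@]2(C)C3=CCC[C@](C(=O)O)(C(=O)OC)[C@H]3CC[C@H]2C | intermediate
21 | methyl (4S,5S,8R,9S,13S,14R)-19-(imidazol-1-yl)-14,15-(isopropylidenedioxy)-19-oxo-13-(triethylsilyloxy)halim-1(10)-en-18-oate | CC1(C)OC[C@@H](O1)[C@@](C)(O[Si](CC)(CC)CC)CC[C@]2(C)C3=CCC[C@](C(=O)n4ccnc4)(C(=O)OC)[C@H]3CC[C@H]2C | intermediate (not isolated)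
22 | methyl (4S,5S,8R,9S,13S,14R)-19-hydroxy-14,15-(isopropylidenedioxy)-13-(triethylsilyloxy)halim-1(10)-en-18-oate | CC1(C)OC[C@@H](O1)[C@@](C)(O[Si](CC)(CC)CC)CC[C@]2(C)C3=CCC[C@](CO)(C(=O)OC)[C@H]3CC[C@H]2C | intermediate
23 | methyl (4R,5S,8R,9S,13S,14R)-19-iodo-14,15-(isopropylidenedioxy)-13-(triethylsilyloxy)halim-1(10)-en-18-oate | CC1(C)OC[C@@H](O1)[C@@](C)(O[Si](CC)(CC)CC)CC[C@]2(C)C3=CCC[C@](CI)(C(=O)OC)[C@H]3CC[C@H]2C | intermediate
24 | methyl (4S,5S,8R,9S,13S,14R)-14,15-(isopropylidenedioxy)-13-(triethylsilyloxy)halim-1(10)-en-18-oate | CC1(C)OC[C@@H](O1)[C@@](C)(O[Si](CC)(CC)CC)CC[C@]2(C)C3=CCC[C@](C)(C(=O)OC)[C@H]3CC[C@H]2C | intermediate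
25 | (4S,5S,8R,9S,13S,14R)-14,15-(isopropylidenedioxy)-13-(triethylsilyloxy)halim-1(10)-en-18-oic acid | CC1(C)OC[C@@H](O1)[C@@](C)(O[Si](CC)(CC)CC)CC[C@]2(C)C3=CCC[C@](C)(C(=O)O)[C@H]3CC[C@H]2C | intermediate
26 | (4S,5S,8R,9S,13S,14R)-13,14,15-trihydroxyhalim-1(10)-en-18-oic acid | OC[C@@H](O)[C@@](C)(O)CC[C@]1(C)C2=CCC[C@](C)(C(=O)O)[C@H]2CC[C@H]1C | intermediate
27 | acetic (4S,5S,8R,9S,13S,14R)-14,15-diacetoxy-13-hydroxyhalim-1(10)-en-18-oic anhydride | CC(=O)OC[C@@H](OC(C)=O)[C@@](C)(O)CC[C@]1(C)C2=CCC[C@](C)(C(=O)OC(C)=O)[C@H]2CC[C@H]1C | intermediate (not isolated)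
28 | (4S,5S,8R,9S,13S,14R)-14,15-diacetoxy-13-hydroxyhalim-1(10)-en-18-oic acid | CC(=O)OC[C@@H](OC(C)=O)[C@@](C)(O)CC[C@]1(C)C2=CCC[C@](C)(C(=O)O)[C@H]2CC[C@H]1C | target

**Totals**
Total step count: 17.
Longest linear sequence: 16 steps (steps 1, 2 and 4 to 17, from ester 1).

**Steps most likely to fail**

Step 11. The [3,3] shift may be slowed by the quaternary C9 next to the allyl unit, so that ketene acetal 18 eliminates to a diene acid or the half ester loses CO2 before ring A closes. The fallback sets out from 16, isolated before lactonisation, and returns at 22. ClCO2Me and pyridine give the methyl carbonate F1. Zerovalent palladium (Pd2(dba)3, dppe, THF, 50 °C) ionises it with inversion, and the malonate attacks the anti π-allyl terminus C5 with a second inversion (Tsuji–Trost alkylation; a six-membered ring against a four-membered one), which should give the ring A diester F2 with the same C5 configuration. LiOH (1 equiv) should saponify the less hindered ester cis to H5 to the half acid F3. LiBH4 reduces the remaining ester beside the carboxylate to the hydroxy acid F4, and Me3SiCHN2 esterifies it to 22.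

Step 5. The facial selectivity at C13 may be poor, or of the Felkin–Anh sense, if the magnesium chelate is not formed; enolisation with β-elimination of the α-alkoxy ketone may compete. The fallback sets out from 6 and returns at 9, setting C13 and C14 by reagent control. Mukaiyama–Michael addition to but-3-en-2-one gives the dione F5. Horner–Wadsworth–Emmons olefination (triethyl phosphonoacetate, NaH) of the methyl ketone gives the (E)-enoate F6. i-Bu2AlH reduces ester and ring ketone to the diol F7. Sharpless asymmetric epoxidation (Ti(OiPr)4, L-(+)-diethyl tartrate, t-BuOOH) gives the (13S,14S)-epoxy alcohol F8. NaOH in t-BuOH/H2O effects Payne rearrangement and hydroxide opening at C15, inverting C14, to the tetrol F9. Me2C(OMe)2 with PPTS gives the terminal acetonide F10, and Dess–Martin oxidation of the ring carbinol gives 9.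

Step 10. Hydride delivery to the twisted, hindered enone may show poor facial selectivity, which would erode C1 and through it C5. The fallback sets out from 15 and returns at 16. Luche reduction (NaBH4, CeCl3, MeOH) gives 16 together with its C1 epimer F11, separable as diastereomers. F11 is inverted by Mitsunobu esterification (4-nitrobenzoic acid, PPh3, DIAD) to the 4-nitrobenzoate F12, and K2CO3 in MeOH cleaves this ester to 16, which is lactonised as in step 10.

**Further compounds**
F1 | step 11 | dimethyl 2-{(3S)-3-[(5R,6S)-5,6-dimethyl-6-SC-cyclohex-1-en-1-yl]-3-(methoxycarbonyloxy)propyl}propanedioate | CC1(C)OC[C@@H](O1)[C@@](C)(O[Si](CC)(CC)CC)CC[C@]2(C)C([C@@H](OC(=O)OC)CCC(C(=O)OC)C(=O)OC)=CCC[C@H]2C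
F2 | step 11 | dimethyl (5S,8R,9S,13S,14R)-14,15-(isopropylidenedioxy)-13-(triethylsilyloxy)halim-1(10)-ene-18,19-dioate | CC1(C)OC[C@@H](O1)[C@@](C)(O[Si](CC)(CC)CC)CC[C@]2(C)C3=CCCC(C(=O)OC)(C(=O)OC)[C@H]3CC[C@H]2C
F3 | step 11 | (4R,5S,8R,9S,13S,14R)-14,15-(isopropylidenedioxy)-19-methoxy-19-oxo-13-(triethylsilyloxy)halim-1(10)-en-18-oic acid | CC1(C)OC[C@@H](O1)[C@@](C)(O[Si](CC)(CC)CC)CC[C@]2(C)C3=CCC[C@](C(=O)OC)(C(=O)O)[C@H]3CC[C@H]2C
F4 | step 11 | (4S,5S,8R,9S,13S,14R)-19-hydroxy-14,15-(isopropylidenedioxy)-13-(triethylsilyloxy)halim-1(10)-en-18-oic acid | CC1(C)OC[C@@H](O1)[C@@](C)(O[Si](CC)(CC)CC)CC[C@]2(C)C3=CCC[C@](CO)(C(=O)O)[C@H]3CC[C@H]2C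
F5 | step 5 | (2S,3R)-2,3-dimethyl-2-(3-oxobutyl)cyclohexan-1-one | CC(=O)CC[C@]1(C)C(=O)CCC[C@H]1C
F6 | step 5 | ethyl (2E)-5-[(1S,2R)-1,2-dimethyl-6-oxocyclohexyl]-3-methylpent-2-enoate | CCOC(=O)/C=C(\C)CC[C@]1(C)C(=O)CCC[C@H]1C
F7 | step 5 | (2E)-5-[(1S,2R)-6-hydroxy-1,2-dimethylcyclohexyl]-3-methylpent-2-en-1-ol (both carbinol epimers) | OC/C=C(\C)CC[C@]1(C)C(O)CCC[C@H]1C
F8 | step 5 | {(2S,3S)-3-[2-((1S,2R)-6-hydroxy-1,2-dimethylcyclohexyl)ethyl]-3-methyloxiran-2-yl}methanol | OC[C@@H]1O[C@@]1(C)CC[C@]2(C)C(O)CCC[C@H]2C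
F9 | step 5 | (2R,3S)-5-[(1S,2R)-6-hydroxy-1,2-dimethylcyclohexyl]-3-methylpentane-1,2,3-triol | OC[C@@H](O)[C@@](C)(O)CC[C@]1(C)C(O)CCC[C@H]1C
F10 | step 5 | (2S,3R)-2-{(3S)-3-[(4R)-2,2-dimethyl-1,3-dioxolan-4-yl]-3-hydroxybutyl}-2,3-dimethylcyclohexan-1-ol (both carbinol epimers) | CC1(C)OC[C@@H](O1)[C@@](C)(O)CC[C@]2(C)C(O)CCC[C@H]2C
F11 | step 10 | dimethyl 2-{(3R)-3-[(5R,6S)-5,6-dimethyl-6-SC-cyclohex-1-en-1-yl]-3-hydroxypropyl}propanedioate | CC1(C)OC[C@@H](O1)[C@@](C)(O[Si](CC)(CC)CC)CC[C@]2(C)C([C@H](O)CCC(C(=O)OC)C(=O)OC)=CCC[C@H]2C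
F12 | step 10 | dimethyl 2-{(3S)-3-[(5R,6S)-5,6-dimethyl-6-SC-cyclohex-1-en-1-yl]-3-(4-nitrobenzoyloxy)propyl}propanedioate | CC1(C)OC[C@@H](O1)[C@@](C)(O[Si](CC)(CC)CC)CC[C@]2(C)C([C@@H](OC(=O)c3ccc(cc3)[N+](=O)[O-])CCC(C(=O)OC)C(=O)OC)=CCC[C@H]2C
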